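Take a small charge: Wednesday's flask sets 0.025 M of substrate against 0.0800 M of activator, and you want the ring after 50 min.

| flask | substrate | activator | remark | time |
|---|---|---|---|---|
| oak | 0.025 M | 0.054 M | run made earlier |  |
| ash | 0.025 M | 0.16 M | run made earlier |  |
| Wednesday's | 0.025 M | 0.0800 M |  | 50 min |
| Tuesday's | 0.050 M | 0.0800 M |  | 50 min |
| Sunday's | 0.10 M | 0.0800 M |  | 50 min |
| Friday's | 0.20 M | 0.0800 M |  | 50 min |

| run | time / min | ring / % | substrate / % |
|---|---|---|---|
| oak | 4.00 | 3 | 71 |
| oak | 8.00 | 10 | 54 |
| oak | 12.0 | 13 | 40 |
| oak | 15.0 | 20 | 32 |
| oak | 20.0 | 30 | 26 |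
| oak | 25.0 | 38 | 19 |
| oak | 30.0 | 44 | 11 |
| ash | 1.50 | 0 | 67 |
| ash | 5.00 | 8 | 29 |
| ash | 8.00 | 18 | 16 |
| ash | 12.0 | 27 | 4 |
| ash | 20.0 | 46 | 1 |
| ash | 25.0 | 57 | 0 |
| ash | 30.0 | 63 | 0 |

(each reading ± 1.5 percentage points)

1. [ring] at the end for Wednesday's, Tuesday's, Sunday's, Friday's, in this order
2. the course of these numbers from the first flask to the last (rises, then falls / falls, then rises / hardly changes / falls all the way / rises all the way)

- "hardly changes" means that all values lie within two and a half points (for a concentration: within two and a half percent of the largest)

Assume one activator per substrate, which the runs suggest but do not prove. Then 0.0800 M is the crossing charge c×, the substrate charge at which the limiting reagent passes from substrate to activator.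

Now bound the ring from above. In the ash run substrate stands at 1 % after 20.0 min, yet ring climbs from 46 % to 63 % by 30.0 min, so an unseen form releases it. Read as first order, the release constant k_r is 0.0378 /min. Even with release starting at once, you get 84.9 % of the smaller charge. So the ceiling is 0.0212 M for Wednesday's flask. It rises with charge up to c×, then stays flat at 0.0679 M.

Now bound it from below. Even if each substrate takes one activator, Wednesday's activator ends at 0.0550 M, which is more than the oak charge of 0.054 M. In the oak run substrate falls with a constant k_a of 0.0770 /min, so I take that constant as a low value for Wednesday's flask. Two first-order steps in series at this k_a give a floor of 0.0181 M. This floor is an estimate and not a strict bound, since a side path would lower the ring.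

Above c× I have no floor, since both runs held substrate at 0.025 M. Friday's 0.20 M lies far past c×. So I commit to a row that climbs to c×, is flat at best beyond it, and may fall.

The forecast gives 0.02 M, 0.037 M, 0.06 M and 0.067 M, rises all the way, with the remark “Both runs used one substrate level, so substrate effects are extrapolated”, and its first value lies inside Wednesday's bracket.

The flasks give 0.0186 M, 0.0325 M, 0.0405 M and 0.0159 M: rises, then falls.

    substrate + ring → side product (k = 0.00790 /M/s)
    substrate + activator → activated form (k = 0.0270 /M/s)
    activated form → ring (k = 6.80 × 10⁻⁴ /s)
    substrate + activated form → open dimer (k = 0.00400 /M/s)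

The row turns at 0.089 M, close to c×, and Wednesday's 0.0186 M stands inside the bracket. In Friday's flask, above c×, activator is down to 0.0591 % of its charge, and ring stands at 0.0159 M, under the ceiling. At 50.0 min, Wednesday's ring forms 157 times as fast as substrate consumes it. Friday's ring, with 30.6 % of the substrate left, is consumed 2.18 times as fast as it forms.

The numbers in the tables stem from a simulated flask with made-up constants; scatter was added.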